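How far has the substrate gone at 8.0 min in the flask, and how much of the unused partner is free?

| flask | substrate | partner | scavenger | remark | time |
|---|---|---|---|---|---|
| autumn | 0.050 M | 0.20 M | 0.040 M | the very flask that is asked about, followed so far |  |
| dusk | 0.034 M | 0.20 M | 0.040 M | run made earlier |  |
| flask | 0.050 M | 0.200 M | 0.0400 M |  | 8.0 min |

| run | time / min | substrate / % | target / % |
|---|---|---|---|
| autumn | 0.833 | 95 | 2 |
| autumn | 1.50 | 86 | 3 |
| autumn | 2.50 | 84 | 7 |
| autumn | 3.00 | 79 | 8 |
| autumn | 4.00 | 75 | 10 |
| dusk | 1.50 | 91 | 3 |
| dusk | 3.00 | 79 | 7 |
| dusk | 5.00 | 69 | 15 |
| dusk | 6.00 | 64 | 18 |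
| dusk | 8.00 | 56 | 25 |

(each reading ± 1.5 percentage points)

1. part of the substrate that has reacted at 8.0 min
2. share of the unused partner that is free and not bound as idle adduct, at 8.0 min

- the earlier runs do not show how much of partner is bound; that part of a forecast is a guess

You can draw the curve of substrate left from its two ends. At the far end, I assume one partner is used per substrate. The whole substrate then takes a quarter of the partner charge, which makes substrate the limiting reagent, so the curve should run towards zero with partner still in excess. One exponential then joins the two ends: the part left is exp(−kt).

The autumn run is this flask followed so far, and its reading of 75% left at 4.00 min gives 0.0719 min⁻¹. This k is the pseudo-first-order constant, the fraction of the remaining substrate lost per minute, and it carries the scatter of that reading. On this curve it is also the slope at the start. At 9.64 min this curve crosses half, and at 8.0 min it stands at 43.7% reacted.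

The dusk run, with 0.034 M of substrate, gives about the same constant, 0.0725 min⁻¹, from its own last reading. No run shows bound partner, so I offer no reckoning of the free share.

The forecast gave 44% reacted (41% to 48%) and 88% free (76% to 99%), noting that “Starting substrate has no visible effect”. The flask gives 43.6% reacted, against my 43.7%, and 97.9% of the unused partner free.

    substrate + partner → intermediate + released group (k = 0.387 M⁻¹ min⁻¹)
    intermediate ⇌ target (K = 16.0, k = 0.304 min⁻¹)
    intermediate ⇌ isomer of the product (K = 10.0, k = 0.0467 min⁻¹)
    partner + released group ⇌ idle adduct, settled at all times (K = 3.87 M⁻¹)
    scavenger + released group → scavenged by-product (k = 11.7 M⁻¹ min⁻¹)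

Now take k in proportion to the partner charge, as the first step of the scheme has it. For the neighbouring flask with 0.80 M of partner, k becomes 0.288 min⁻¹, which gives 90.0% reacted at 8.0 min. That flask gives 90.3%, with target at 60.4% of the substrate charged.

(The readings are simulated on assumed constants; the scatter is artificial.)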